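Assumption: the stereocentre in the SMILES is (R) at C-2 of the propan-1-one chain (worked out from the SMILES); potassium (R)-glycidate, MOMCl and prenyl bromide are taken as commercial.

## Retrosynthetic overview

1. The target comes from its tris-MOM ether by mild acid. No ring is formed anywhere: both benzene rings are bought intact (resorcinol, 4-bromophenol).
2. Key disconnection, aryl–C(=O): the C2v-symmetric 2-prenylresorcinol bis-MOM ether is lithiated at one of its two equivalent ortho sites and acylated by the dilithio salt of an unprotected (R)-3-aryl-lactic acid. This step breaks the symmetry and joins the two halves.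
3. The (R)-aryl-lactic acid comes from Cu-catalysed C3 opening of potassium (R)-glycidate by the B-ring Grignard. The stereocentre is purchased and never becomes a reacting centre.
4. Prenyl groups: A ring by C2 lithiation/prenylation of resorcinol bis-MOM ether (symmetry retained); B ring by ortho C-prenylation of 4-bromophenol.
5. Order: A fragment (2 steps) and B fragment (3 steps) in parallel, then union, then global deprotection.

## Route

**Step 1**
Reactants: 1 resorcinol; 2 chloromethyl methyl ether (MOMCl)
Product: 3, 1,3-bis(methoxymethoxy)benzene
Conditions: NaH (2.4 equiv), DMF, 0 °C; MOMCl (2.4 equiv), 0 → 23 °C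
Reagents that add atoms: MOMCl, COCCl
Why: Williamson-type O-alkylation of both phenoxides installs two MOM ethers that serve as protecting groups and as ortho-directing groups.

**Step 2**
Reactants: 3; 4 prenyl bromide (1-bromo-3-methylbut-2-ene)
Product: 5, 1,3-bis(methoxymethoxy)-2-(3-methylbut-2-en-1-yl)benzene (mirror-symmetric)
Conditions: n-BuLi (1.1 equiv), THF, 0 → 23 °C, 1 h; CuI (0.2 equiv), then 4, –78 → 23 °C
Reagents that add atoms: prenyl bromide, CC(C)=CCBr
Why: Directed ortho-metalation occurs at C2, the site flanked by both OMOM groups, and Cu-mediated SN2 allylation gives the linear prenyl group while keeping the arene C2v-symmetric.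

**Step 3**
Reactants: 6 4-bromophenol; 4 prenyl bromide
Product: 7, 4-bromo-2-(3-methylbut-2-en-1-yl)phenol
Conditions: NaH (1.1 equiv), toluene, 0 °C; 4 (1.0 equiv), 23 °C, 16 h
Reagents that add atoms: prenyl bromide, CC(C)=CCBr
Why: Ortho C-alkylation of a tight ion-paired sodium phenoxide in a non-polar solvent; para is blocked by Br and the two ortho sites are equivalent, so only one C-prenyl isomer forms (O-prenyl ether is the separable by-product).

**Step 4**
Reactants: 7; 2 MOMCl
Product: 8, 4-bromo-1-(methoxymethoxy)-2-(3-methylbut-2-en-1-yl)benzene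
Conditions: i-Pr2NEt (1.5 equiv), MOMCl (1.3 equiv), CH2Cl2, 0 → 23 °C
Reagents that add atoms: MOMCl, COCCl
Why: Base-mediated O-alkylation (MOM protection) masks the phenol for Grignard formation; the amine base scavenges HCl so the prenyl alkene is untouched.

**Step 5**
Reactants: 8; 9 potassium (R)-glycidate [potassium (2R)-oxirane-2-carboxylate]
Product: 10, (2R)-2-hydroxy-3-[4-(methoxymethoxy)-3-(3-methylbut-2-en-1-yl)phenyl]propanoic acid
Conditions: Mg, THF, 45 °C (ArMgBr, 1.3 equiv); CuI (10 mol %), 9 (1.0 equiv, THF suspension), –30 → 0 °C; aq. NaHSO4 to pH 3, 0 °C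
Reagents that add atoms: potassium (R)-glycidate, [K+].[O-]C(=O)[C@H]1CO1
Why: Cu(I)-catalysed SN2 epoxide opening by the aryl Grignard at the unsubstituted C3 of the glycidate salt (the carboxylate is inert to RMgX); C2 is not a reacting centre, so the purchased configuration is carried over and the descriptor stays R.

**Step 6 (key step)**
Reactants: 5 (3.4 equiv); 10 (1.0 equiv)
Product: 11, (2R)-1-[2,4-bis(methoxymethoxy)-3-(3-methylbut-2-en-1-yl)phenyl]-2-hydroxy-3-[4-(methoxymethoxy)-3-(3-methylbut-2-en-1-yl)phenyl]propan-1-one
Conditions: 5, n-BuLi (3.2 equiv), TMEDA (3.2 equiv), THF, 0 °C, 1.5 h; add 10 in THF, –78 → 23 °C, 4 h; TMSCl quench, then 1 M HCl, 0 °C, 10 min (about 2 equiv of 5 recovered)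
Reagents that add atoms: none beyond the two listed reactants (n-BuLi, TMEDA and TMSCl leave no atoms)
Why: OMOM-directed ortho-lithiation of 5 (C4 and C6 are equivalent, so one aryllithium forms) followed by the classical organolithium–lithium carboxylate ketone synthesis; two equivalents of ArLi deprotonate OH and CO2H, the third adds to give a gem-diolate that cannot enolise or over-add and releases the ketone only on quench, so the (R) centre is untouched.

**Step 7**
Reactants: 11
Product: 12, glycybridin C, (2R)-1-[2,4-dihydroxy-3-(3-methylbut-2-en-1-yl)phenyl]-2-hydroxy-3-[4-hydroxy-3-(3-methylbut-2-en-1-yl)phenyl]propan-1-one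
Conditions: 3 M aq. HCl/MeOH (1:10), 40 °C, 2 h
Reagents that add atoms: none
Why: Acid-catalysed acetal solvolysis removes the three aryl MOM groups; dilute HCl/MeOH at ≤40 °C is the standard unmasking for ortho-prenylphenols (no chroman formation expected) and is too mild to enolise the hydrogen-bonded α-hydroxy ketone, so the (R) configuration should be retained.

## Compound list

1 | resorcinol | Oc1cccc(O)c1 | starting material
2 | chloromethyl methyl ether (MOMCl) | COCCl | starting material (reagent)
3 | 1,3-bis(methoxymethoxy)benzene | COCOc1cccc(OCOC)c1 | intermediate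
4 | prenyl bromide | CC(C)=CCBr | starting material (reagent)
5 | 1,3-bis(methoxymethoxy)-2-(3-methylbut-2-en-1-yl)benzene | COCOc1cccc(OCOC)c1CC=C(C)C | intermediate
6 | 4-bromophenol | Oc1ccc(Br)cc1 | starting material
7 | 4-bromo-2-(3-methylbut-2-en-1-yl)phenol | CC(C)=CCc1cc(Br)ccc1O | intermediate
8 | 4-bromo-1-(methoxymethoxy)-2-(3-methylbut-2-en-1-yl)benzene | COCOc1ccc(Br)cc1CC=C(C)C | intermediate
9 | potassium (2R)-oxirane-2-carboxylate | [K+].[O-]C(=O)[C@H]1CO1 | starting material
10 | (2R)-2-hydroxy-3-[4-(methoxymethoxy)-3-prenylphenyl]propanoic acid | OC(=O)[C@H](O)Cc1ccc(OCOC)c(CC=C(C)C)c1 | intermediate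
11 | (2R)-1-[2,4-bis(methoxymethoxy)-3-prenylphenyl]-2-hydroxy-3-[4-(methoxymethoxy)-3-prenylphenyl]propan-1-one | COCOc1ccc(C[C@@H](O)C(=O)c2ccc(OCOC)c(CC=C(C)C)c2OCOC)cc1CC=C(C)C | intermediate
12 | glycybridin C | CC(C)=CCc1cc(C[C@@H](O)C(=O)c2ccc(O)c(CC=C(C)C)c2O)ccc1O | target

## Summary

Total steps: 7. Longest linear sequence: 5 (steps 3–7 from 4-bromophenol); the resorcinol branch (steps 1–2) joins at step 6.

Steps most likely to fail:

1. **Step 6.** The aryllithium may add sluggishly to the polyanionic α-alkoxide carboxylate, or n-BuLi may deprotonate the benzylic/allylic CH2 of 5 instead of the ring. Fallback: abandon the carboxylate and C–H lithiation. Convert 10 into its O-TBS Weinreb amide and add the aryllithium made by Br/Li exchange from 1-bromo-2,4-bis(methoxymethoxy)-3-prenylbenzene (built from 4-bromoresorcinol).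
2. **Step 5.** The poorly soluble glycidate salt may open slowly or with the wrong regiochemistry. Fallback: drop the epoxide opening and take the stereocentre from D-tyrosine instead. Diazotisation with retention gives (R)-4-hydroxyphenyllactic acid, which is then esterified, ortho-C-prenylated, MOM-protected and saponified to 10.
3. **Step 7.** Triple MOM removal could cyclise an ortho-prenylphenol to a chroman or erode ee at the α-ketol (check by chiral HPLC). Fallback: change the protecting-group plan to THP ethers on all three phenols. OTHP is also an ortho-directing group, and the end-game then needs only PPTS/EtOH at room temperature.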